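**Plan**
- **Cuts.** First the five O-protecting groups, the O–CH3 bond and the aryl–butyryl bond of ring B. Then, inside ring B, C5–C6 (C-methyl carbon to methoxy carbon) and C3–C4 (butyryl-bearing carbon to the oxygenated carbon beside the C-methyl carbon); this takes ring B apart into a 4-(ring A-methyl)-3-alkoxycyclobutenone and a 1-siloxypropyne. Last, the cyclobutenone is cut into a ring A-CH2-substituted ketene and an alkoxyacetylene.
- **Enabling feature.** Ring B (C1 bridge carbon, C2 OH, C3 butyryl, C4 OH, C5 CH3, C6 OCH3) bears oxygen on the alternate carbons C2, C4 and C6. These are the 3-alkoxy oxygen of a cyclobutenone, the oxygen of an ynol ether and the carbonyl oxygen of a ketene.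
- **Forward order.** Ring A is bought (2,4,6-trihydroxytoluene), filled up (CHO, pentanoyl), benzylated and extended by two carbons to a propanoyl chloride. The four-membered ring follows, then ring B. The CH2 bridge is bonded to ring A before ring B exists, so scrambling of the halves has no pathway.
- **Oxygen differentiation.** The three ring B oxygens arrive differentiated (free OH, silyl ether, isopropyl ether). The free OH becomes OCH3, and no ethyl or methyl ether has to be cleaved beside it at the end.
- **Stereochemistry.** The target has no stereocentre. The cyclobutenone stereocentre is racemic and disappears on aromatisation.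

Key step: step 9

Assumption: the target is taken as the achiral triphenol/diphenol tautomer drawn by its SMILES.
Notation: ArA = 2,4,6-tris(benzyloxy)-3-methyl-5-pentanoylphenyl. Ring B locants are those given in the plan.

Step 1
Reactants: 1 2,4,6-trihydroxytoluene
Product: 3 2,4,6-trihydroxy-3-methylbenzaldehyde, via aryl iminium chloride 2 (not isolated)
Conditions: POCl3 (1.1 equiv), DMF, EtOAc, 0 °C → rt; then H2O, 50 °C
Reagents that add atoms: N,N-dimethylformamide CN(C)C=O; water O
Why: Vilsmeier–Haack formylation: the chloroiminium ion attacks one of the two equivalent free ring carbons of the very electron-rich triphenol, the iminium group of 2 shuts the ring down against a second attack, and water releases the aldehyde.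

Step 2
Reactants: 3 2,4,6-trihydroxy-3-methylbenzaldehyde; 4 pentanoyl chloride
Product: 5 2,4,6-trihydroxy-3-methyl-5-pentanoylbenzaldehyde
Conditions: TiCl4 (4 equiv), CH2Cl2, 0 °C → rt; 1 M HCl
Reagents that add atoms: none
Why: Friedel–Crafts C-acylation at the only ring C–H left, which three OH groups keep nucleophilic in spite of the formyl group; the aldehyde is installed before the ketone because an ortho-hydroxyaryl alkyl ketone would be diverted to a chromone by the Vilsmeier reagent.

Step 3
Reactants: 5 2,4,6-trihydroxy-3-methyl-5-pentanoylbenzaldehyde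
Product: 6 2,4,6-tris(benzyloxy)-3-methyl-5-pentanoylbenzaldehyde
Conditions: BnBr (4.5 equiv), K2CO3 (6 equiv), n-Bu4NI (cat), DMF, 60 °C
Reagents that add atoms: benzyl bromide BrCc1ccccc1
Why: Williamson etherification in a dipolar aprotic solvent: the two carbonyl groups drain carbon nucleophilicity from the fully substituted ring, so exhaustive O-benzylation of the three hydrogen-bonded phenols should win over dearomatising C-benzylation.

Step 4
Reactants: 6 2,4,6-tris(benzyloxy)-3-methyl-5-pentanoylbenzaldehyde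
Product: 9 3-ArA-propanoic acid, via arylidene Meldrum's acid 7 (not isolated), via benzyl Meldrum's acid 8 (not isolated)
Conditions: Meldrum's acid (1.1 equiv), HCO2H–Et3N (5:2), 95 °C
Reagents that add atoms: Meldrum's acid CC1(C)OC(=O)CC(=O)O1
Why: Knoevenagel condensation to 7, conjugate hydride transfer from formate to give 8, then hydrolysis by the water of condensation and loss of acetone and CO2 run in one flask, a known reductive two-carbon homologation of aryl aldehydes that uses no hydrogenation catalyst and so spares the benzyl ethers and the shielded ketone.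

Step 5
Reactants: 9 3-ArA-propanoic acid
Product: 10 3-ArA-propanoyl chloride
Conditions: (COCl)2 (1.5 equiv), DMF (cat), CH2Cl2, 0 °C → rt; evaporated and used at once
Reagents that add atoms: oxalyl chloride O=C(Cl)C(=O)Cl
Why: Standard acid chloride formation catalysed by the DMF-derived chloroiminium ion; ring A has no free position for an intramolecular Friedel–Crafts closure, and prompt use forestalls attack of an ortho benzyloxy oxygen on the acyl chloride.

Step 6
Reactants: 11 propan-2-ol; 12 trichloroethene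
Product: 16 isopropoxyacetylene, via dichlorovinyl ether 13 (not isolated), via chloroethynyl ether 14 (not isolated), via lithium acetylide 15 (not isolated)
Conditions: KH (2 equiv), THF, 0 °C; 12, −50 °C → rt; n-BuLi (2.5 equiv), −78 → −40 °C; H2O; kept cold as a dried, assayed THF–hexane solution
Reagents that add atoms: none
Why: One-flask ynol ether synthesis from trichloroethene: net substitution of chloride by the alkoxide gives the (E)-dichlorovinyl ether 13, n-BuLi eliminates HCl to 14 and exchanges the remaining chlorine for lithium, and protonation of 15 gives the terminal alkyne.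

Step 7
Reactants: 10 3-ArA-propanoyl chloride; 16 isopropoxyacetylene
Product: 18 rac-4-(ArA-methyl)-3-isopropoxycyclobut-2-en-1-one, via alkylketene 17 (not isolated)
Conditions: 16 (3 equiv), Et3N (1.3 equiv, slow addition), THF–hexane, 0 °C → rt
Reagents that add atoms: none
Why: Dehydrochlorination to ketene 17 followed by ketene–alkoxyacetylene [2+2] cycloaddition, in which the nucleophilic terminal alkyne carbon bonds to the ketene carbonyl carbon so that O-i-Pr sits at C3 and the ArA-methyl group at C4; the C4 stereocentre forms without control (racemate) and is erased in step 9.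

Step 8
Reactants: 19 propyne
Product: 22 triisopropyl(prop-1-yn-1-yloxy)silane, via propynyllithium 20 (not isolated), via lithium ynolate 21 (not isolated)
Conditions: n-BuLi, THF, −78 °C; t-BuOOLi [t-BuOOH + LiN(SiMe3)2], −78 → 0 °C; i-Pr3SiOTf, −78 → 0 °C
Reagents that add atoms: tert-butyl hydroperoxide CC(C)(C)OO; triisopropylsilyl trifluoromethanesulfonate CC(C)[Si](C(C)C)(C(C)C)OS(=O)(=O)C(F)(F)F
Why: Electrophilic oxygenation of an alkynyllithium by t-BuOOLi gives ynolate 21, and the bulky silyl triflate silylates it on oxygen, the established entry to thermally robust siloxyalkynes.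

Step 9
Reactants: 18 rac-4-(ArA-methyl)-3-isopropoxycyclobut-2-en-1-one; 22 triisopropyl(prop-1-yn-1-yloxy)silane
Product: 27 2-(ArA-methyl)-3-isopropoxy-6-methyl-5-(triisopropylsiloxy)phenol, via vinylketene 23 (not isolated), via vinylcyclobutenone 24 (not isolated), via dienylketene 25 (not isolated), via cyclohexadienone 26 (not isolated)
Conditions: 22 (2 equiv), PhMe (0.5 M), sealed tube, Ar, dark, 110 °C then 135 °C
Reagents that add atoms: none
Why: Danheiser benzannulation in its siloxyalkyne form is the closest known reaction type: heat opens 18 by a conrotatory 4π electrocyclic reaction, the ArA-methyl group turning outward, to vinylketene 23, whose C=C=O unit adds [2+2] to 22 to give vinylcyclobutenone 24. A second, reversible 4π opening gives dienylketene 25, ring B closes by disrotatory 6π electrocyclisation between the ketene carbon and the carbon that carries the bridge CH2, and dienone 26 tautomerises to phenol 27. Net, the bonds C5–C6 and C3–C4 of ring B are new, and the C1–C4 bond of 18 is broken and made again as C6–C1 of ring B. Only the orientation of the [2+2] step has to be controlled: donation from the siloxy oxygen makes the CH3-bearing alkyne carbon the nucleophilic one, it bonds to the electrophilic carbonyl carbon of 23, and OSi(i-Pr)3 therefore lands 1,3 to the new OH and next to the lone ring C–H. The stereocentres of 18, 24 and 26 are transient and vanish on ring opening or aromatisation, so nothing has to be controlled there. A silyl ynol ether is chosen because, unlike an ethyl one, it cannot lose an alkene by a retro-ene reaction at these temperatures, and light is kept out because the pentanoyl ketone of ring A would abstract its own γ-hydrogen when excited.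

Step 10
Reactants: 27 2-(ArA-methyl)-3-isopropoxy-6-methyl-5-(triisopropylsiloxy)phenol
Product: 28 2-(ArA-methyl)-1-isopropoxy-3-methoxy-4-methyl-5-(triisopropylsiloxy)benzene
Conditions: MeI (3 equiv), K2CO3 (2 equiv), acetone, reflux
Reagents that add atoms: iodomethane CI
Why: Williamson O-methylation of the one free phenol of 27, so that the site of the OCH3 group needs no selectivity, while K2CO3 in acetone neither enolises the ketone nor touches the silyl ether.

Step 11
Reactants: 28 2-(ArA-methyl)-1-isopropoxy-3-methoxy-4-methyl-5-(triisopropylsiloxy)benzene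
Product: 30 1-(benzyloxy)-4-(ArA-methyl)-5-isopropoxy-3-methoxy-2-methylbenzene, via ammonium phenoxide 29 (not isolated)
Conditions: n-Bu4NF (1.1 equiv), THF, 0 °C; then BnBr (1.5 equiv), rt
Reagents that add atoms: benzyl bromide BrCc1ccccc1
Why: Fluoride-induced desilylation to phenoxide 29 and Williamson benzylation in the same flask exchange the bulky, weakly donating silyl ether beside the last ring C–H for a slim, strongly donating ether that falls in the final step.

Step 12
Reactants: 30 1-(benzyloxy)-4-(ArA-methyl)-5-isopropoxy-3-methoxy-2-methylbenzene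
Product: 31 1-[2-(benzyloxy)-5-(ArA-methyl)-6-isopropoxy-4-methoxy-3-methylphenyl]butan-1-one
Conditions: n-PrCO2H (3 equiv), (CF3CO)2O (3 equiv), CH2Cl2, 0 °C → rt
Reagents that add atoms: butanoic acid CCCC(=O)O
Why: Friedel–Crafts acylation by the mixed anhydride of butanoic and trifluoroacetic acid, a metal-free method that acylates 1,3,5-trialkoxybenzenes at room temperature: ring B offers a single C–H (ortho to two ethers and para to the third), ring A is full and deactivated, and aryl benzyl and isopropyl ethers, which TiCl4 or AlCl3 would strip, tolerate dilute CF3CO2H.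

Step 13
Reactants: 31 1-[2-(benzyloxy)-5-(ArA-methyl)-6-isopropoxy-4-methoxy-3-methylphenyl]butan-1-one
Product: 32 1-{3-[(3-butanoyl-2,4-dihydroxy-6-methoxy-5-methylphenyl)methyl]-2,4,6-trihydroxy-5-methylphenyl}pentan-1-one (target)
Conditions: BCl3 (12 equiv), C6HMe5 (15 equiv), CH2Cl2, −78 → 0 °C; MeOH, then 1 M HCl
Reagents that add atoms: none
Why: Lewis acid ether cleavage graded by cation stability: BCl3 removes aryl benzyl ethers at −78 °C when C6HMe5 traps the benzyl cation and aryl isopropyl ethers on warming to 0 °C, whereas an aryl methyl ether that is not ortho to a carbonyl group (here it is para to the butyryl group) is left intact.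

**Compound list**
1 | 2,4,6-trihydroxytoluene | Cc1c(O)cc(O)cc1O | starting material
2 | N-[(2,4,6-trihydroxy-3-methylphenyl)methylidene]-N-methylmethanaminium chloride | Cc1c(O)cc(O)c(C=[N+](C)C)c1O.[Cl-] | intermediate
3 | 2,4,6-trihydroxy-3-methylbenzaldehyde | Cc1c(O)cc(O)c(C=O)c1O | intermediate
4 | pentanoyl chloride | CCCCC(=O)Cl | starting material
5 | 2,4,6-trihydroxy-3-methyl-5-pentanoylbenzaldehyde | CCCCC(=O)c1c(O)c(C)c(O)c(C=O)c1O | intermediate
6 | 2,4,6-tris(benzyloxy)-3-methyl-5-pentanoylbenzaldehyde | CCCCC(=O)c1c(OCc2ccccc2)c(C)c(OCc2ccccc2)c(C=O)c1OCc1ccccc1 | intermediate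
7 | 5-(ArA-methylidene)-2,2-dimethyl-1,3-dioxane-4,6-dione | CCCCC(=O)c1c(OCc2ccccc2)c(C)c(OCc2ccccc2)c(C=C2C(=O)OC(C)(C)OC2=O)c1OCc1ccccc1 | intermediate
8 | 5-(ArA-methyl)-2,2-dimethyl-1,3-dioxane-4,6-dione | CCCCC(=O)c1c(OCc2ccccc2)c(C)c(OCc2ccccc2)c(CC2C(=O)OC(C)(C)OC2=O)c1OCc1ccccc1 | intermediate
9 | 3-ArA-propanoic acid | CCCCC(=O)c1c(OCc2ccccc2)c(C)c(OCc2ccccc2)c(CCC(=O)O)c1OCc1ccccc1 | intermediate
10 | 3-ArA-propanoyl chloride | CCCCC(=O)c1c(OCc2ccccc2)c(C)c(OCc2ccccc2)c(CCC(=O)Cl)c1OCc1ccccc1 | intermediate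
11 | propan-2-ol | CC(C)O | starting material
12 | trichloroethene | ClC=C(Cl)Cl | starting material
13 | (E)-1,2-dichlorovinyl isopropyl ether | CC(C)O/C(Cl)=C\Cl | intermediate
14 | chloroethynyl isopropyl ether | CC(C)OC#CCl | intermediate
15 | lithium isopropoxyacetylide | CC(C)OC#C[Li] | intermediate
16 | isopropoxyacetylene, 2-(ethynyloxy)propane | CC(C)OC#C | intermediate
17 | (ArA-methyl)ketene, 3-ArA-prop-1-en-1-one | O=C=CCc1c(OCc2ccccc2)c(C)c(OCc2ccccc2)c(C(=O)CCCC)c1OCc1ccccc1 | intermediate
18 | rac-4-(ArA-methyl)-3-isopropoxycyclobut-2-en-1-one | O=C1C=C(OC(C)C)C1Cc1c(OCc2ccccc2)c(C)c(OCc2ccccc2)c(C(=O)CCCC)c1OCc1ccccc1 | intermediate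
19 | propyne | CC#C | starting material
20 | prop-1-ynyllithium | CC#C[Li] | intermediate
21 | lithium prop-1-yn-1-olate | CC#C[O-].[Li+] | intermediate
22 | triisopropyl(prop-1-yn-1-yloxy)silane | CC#CO[Si](C(C)C)(C(C)C)C(C)C | intermediate
23 | (3Z)-5-ArA-3-isopropoxypenta-1,3-dien-1-one (CH2ArA trans to the ketenyl carbon) | O=C=C/C(OC(C)C)=C/Cc1c(OCc2ccccc2)c(C)c(OCc2ccccc2)c(C(=O)CCCC)c1OCc1ccccc1 | intermediate
24 | rac-4-[(Z)-3-ArA-1-isopropoxyprop-1-enyl]-2-methyl-3-(triisopropylsiloxy)cyclobut-2-en-1-one | O=C1C(C)=C(O[Si](C(C)C)(C(C)C)C(C)C)C1/C(OC(C)C)=C/Cc1c(OCc2ccccc2)c(C)c(OCc2ccccc2)c(C(=O)CCCC)c1OCc1ccccc1 | intermediate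
25 | (3E,5Z)-7-ArA-5-isopropoxy-2-methyl-3-(triisopropylsiloxy)hepta-1,3,5-trien-1-one | O=C=C(C)/C(O[Si](C(C)C)(C(C)C)C(C)C)=C\C(OC(C)C)=C\Cc1c(OCc2ccccc2)c(C)c(OCc2ccccc2)c(C(=O)CCCC)c1OCc1ccccc1 | intermediate
26 | rac-6-(ArA-methyl)-5-isopropoxy-2-methyl-3-(triisopropylsiloxy)cyclohexa-2,4-dien-1-one | O=C1C(C)=C(O[Si](C(C)C)(C(C)C)C(C)C)C=C(OC(C)C)C1Cc1c(OCc2ccccc2)c(C)c(OCc2ccccc2)c(C(=O)CCCC)c1OCc1ccccc1 | intermediate
27 | 2-(ArA-methyl)-3-isopropoxy-6-methyl-5-(triisopropylsiloxy)phenol (ring B: C2 O-i-Pr, C3 H, C4 OSi(i-Pr)3, C5 CH3, C6 OH) | Oc1c(C)c(O[Si](C(C)C)(C(C)C)C(C)C)cc(OC(C)C)c1Cc1c(OCc2ccccc2)c(C)c(OCc2ccccc2)c(C(=O)CCCC)c1OCc1ccccc1 | intermediate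
28 | 2-(ArA-methyl)-1-isopropoxy-3-methoxy-4-methyl-5-(triisopropylsiloxy)benzene | COc1c(C)c(O[Si](C(C)C)(C(C)C)C(C)C)cc(OC(C)C)c1Cc1c(OCc2ccccc2)c(C)c(OCc2ccccc2)c(C(=O)CCCC)c1OCc1ccccc1 | intermediate
29 | tetrabutylammonium 4-(ArA-methyl)-5-isopropoxy-3-methoxy-2-methylphenoxide | COc1c(C)c([O-])cc(OC(C)C)c1Cc1c(OCc2ccccc2)c(C)c(OCc2ccccc2)c(C(=O)CCCC)c1OCc1ccccc1.CCCC[N+](CCCC)(CCCC)CCCC | intermediate
30 | 1-(benzyloxy)-4-(ArA-methyl)-5-isopropoxy-3-methoxy-2-methylbenzene | COc1c(C)c(OCc2ccccc2)cc(OC(C)C)c1Cc1c(OCc2ccccc2)c(C)c(OCc2ccccc2)c(C(=O)CCCC)c1OCc1ccccc1 | intermediate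
31 | 1-[2-(benzyloxy)-5-(ArA-methyl)-6-isopropoxy-4-methoxy-3-methylphenyl]butan-1-one | COc1c(C)c(OCc2ccccc2)c(C(=O)CCC)c(OC(C)C)c1Cc1c(OCc2ccccc2)c(C)c(OCc2ccccc2)c(C(=O)CCCC)c1OCc1ccccc1 | intermediate
32 | 1-{3-[(3-butanoyl-2,4-dihydroxy-6-methoxy-5-methylphenyl)methyl]-2,4,6-trihydroxy-5-methylphenyl}pentan-1-one | CCCCC(=O)c1c(O)c(C)c(O)c(Cc2c(O)c(C(=O)CCC)c(O)c(C)c2OC)c1O | target

**Step count**
- Total step count: 13.
- Longest linear sequence: 11 steps (1, 2, 3, 4, 5, 7, 9, 10, 11, 12, 13, starting from 1).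
- Steps 6 and 8 are one-step side branches.

**Steps most likely to fail**

**Step 9.**
- What may go wrong: the vinylogous ester resonance of 18 may raise the barrier of the first ring opening. The low stationary concentration of 23 would then be lost to ketene dimerisation or to O-acylation of phenol already formed. The cascade may also stall at 24 because the alkenyl group turns outward on ring opening.
- Fallback route: it sets out from aldehyde 6 (and from 1 for the second half) and comes back at target 32.
- NaBH4 (MeOH–THF, 0 °C) reduces only the aldehyde of 6, because the ketone is shielded by two ortho ethers. This gives 1-[2,4,6-tris(benzyloxy)-3-(hydroxymethyl)-5-methylphenyl]pentan-1-one F1.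
- Ring B is made as a finished nucleophile. Compound 1 with butanoyl chloride and AlCl3 gives 1-(2,4,6-trihydroxy-3-methylphenyl)butan-1-one F2.
- The only OH of F2 not hydrogen-bonded to the ketone (the one para to it) is methylated with Me2SO4 (1 equiv) and K2CO3 in acetone. This gives 1-(2,6-dihydroxy-4-methoxy-3-methylphenyl)butan-1-one F3.
- Acid-catalysed Friedel–Crafts benzylation (cat TsOH, CH2Cl2, rt) joins the benzylic cation of F1 to the single free ring carbon of F3. This gives 1-{2,4,6-tris(benzyloxy)-3-[(3-butanoyl-2,4-dihydroxy-6-methoxy-5-methylphenyl)methyl]-5-methylphenyl}pentan-1-one F4.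
- Hydrogenolysis (H2, Pd/C, EtOAc) then leads to 32.

**Step 12.**
- What may go wrong: the last ring C–H is buttressed by two ortho ethers whose alkyl groups are pushed towards it. Acylation may be too slow, so that acid-induced loss of benzyl groups or ipso attack at the bridge carbon with cleavage of the diarylmethane competes.
- Fallback route: it sets out from 30 and comes back at 31, and brings in the carbonyl carbon as a smaller electrophile.
- Vilsmeier–Haack formylation (POCl3, DMF, 0 → 60 °C) gives 2-(benzyloxy)-5-(ArA-methyl)-6-isopropoxy-4-methoxy-3-methylbenzaldehyde F5.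
- n-PrMgCl (THF, −78 °C) adds to the aldehyde in preference to the doubly ortho-shielded pentanoyl ketone. This gives rac-1-[2-(benzyloxy)-5-(ArA-methyl)-6-isopropoxy-4-methoxy-3-methylphenyl]butan-1-ol F6.
- Dess–Martin periodinane (CH2Cl2, rt) oxidises F6 to 31.

**Step 7.**
- What may go wrong: dimerisation of the monoalkylketene, and addition of HCl from the ammonium salt to the ynol ether, may outrun the cycloaddition.
- Fallback route: it sets out from acid 9 and comes back at phenol 27. It reaches the vinylketene without a four-membered ring precursor.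
- Chain extension of 9 (carbonyldiimidazole, then Mg(O2CCH2CO2Et)2, THF; Claisen-type acylation with decarboxylation) gives ethyl 5-ArA-3-oxopentanoate F7.
- HC(O-i-Pr)3, i-PrOH and cat TsOH convert F7 into ethyl (E)-5-ArA-3-isopropoxypent-2-enoate F8.
- LiOH (THF–H2O) gives (E)-5-ArA-3-isopropoxypent-2-enoic acid F9.
- 1-Chloro-N,N,2-trimethylpropenylamine (CH2Cl2, 0 °C, neutral) gives (E)-5-ArA-3-isopropoxypent-2-enoyl chloride F10.
- Slow addition of Et3N to F10 and 22 in warm toluene removes HCl in the 1,4 sense (γ-deprotonation). This gives the same vinylketene 23 (either alkene geometry serves), which runs through 24, 25 and 26 to 27 on further heating.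

Further compounds
F1 | step 9 | 1-[2,4,6-tris(benzyloxy)-3-(hydroxymethyl)-5-methylphenyl]pentan-1-one | OCc1c(OCc2ccccc2)c(C)c(OCc2ccccc2)c(C(=O)CCCC)c1OCc1ccccc1
F2 | step 9 | 1-(2,4,6-trihydroxy-3-methylphenyl)butan-1-one | CCCC(=O)c1c(O)cc(O)c(C)c1O
F3 | step 9 | 1-(2,6-dihydroxy-4-methoxy-3-methylphenyl)butan-1-one | CCCC(=O)c1c(O)cc(OC)c(C)c1O
F4 | step 9 | 1-{2,4,6-tris(benzyloxy)-3-[(3-butanoyl-2,4-dihydroxy-6-methoxy-5-methylphenyl)methyl]-5-methylphenyl}pentan-1-one | CCCC(=O)c1c(O)c(C)c(OC)c(Cc2c(OCc3ccccc3)c(C)c(OCc3ccccc3)c(C(=O)CCCC)c2OCc2ccccc2)c1O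
F5 | step 12 | 2-(benzyloxy)-5-(ArA-methyl)-6-isopropoxy-4-methoxy-3-methylbenzaldehyde | COc1c(C)c(OCc2ccccc2)c(C=O)c(OC(C)C)c1Cc1c(OCc2ccccc2)c(C)c(OCc2ccccc2)c(C(=O)CCCC)c1OCc1ccccc1
F6 | step 12 | rac-1-[2-(benzyloxy)-5-(ArA-methyl)-6-isopropoxy-4-methoxy-3-methylphenyl]butan-1-ol | COc1c(C)c(OCc2ccccc2)c(C(O)CCC)c(OC(C)C)c1Cc1c(OCc2ccccc2)c(C)c(OCc2ccccc2)c(C(=O)CCCC)c1OCc1ccccc1
F7 | step 7 | ethyl 5-ArA-3-oxopentanoate | CCOC(=O)CC(=O)CCc1c(OCc2ccccc2)c(C)c(OCc2ccccc2)c(C(=O)CCCC)c1OCc1ccccc1
F8 | step 7 | ethyl (E)-5-ArA-3-isopropoxypent-2-enoate | CCOC(=O)/C=C(/OC(C)C)CCc1c(OCc2ccccc2)c(C)c(OCc2ccccc2)c(C(=O)CCCC)c1OCc1ccccc1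
F9 | step 7 | (E)-5-ArA-3-isopropoxypent-2-enoic acid | OC(=O)/C=C(/OC(C)C)CCc1c(OCc2ccccc2)c(C)c(OCc2ccccc2)c(C(=O)CCCC)c1OCc1ccccc1
F10 | step 7 | (E)-5-ArA-3-isopropoxypent-2-enoyl chloride | ClC(=O)/C=C(/OC(C)C)CCc1c(OCc2ccccc2)c(C)c(OCc2ccccc2)c(C(=O)CCCC)c1OCc1ccccc1
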